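**Retrosynthetic overview**

- Ring C is a 6'-pentylresorcylic acid (C1' CO2H, C2' and C4' OH, C6' pentyl) with one extra oxygen, the diaryl ether oxygen on C5'. The plan rests on the neighbouring C4'/C5' oxygens, which map onto an α-oxygenated methyl ketone.
- Target ⇒ (hydrogenolysis, dehydrogenation) 5'-aryloxy cyclohexane-1,3-dione carboxylate ⇒ (C1'–C6' Michael, C2'–C3' Claisen) dibenzyl malonate + an α-aryloxy enone that already holds the O–C5' bond.
- Enone ⇒ (C5'=C6' Horner–Wadsworth–Emmons with hexanal; O–C5' by carbene O–H insertion at an sp3 carbon) 8-hydroxyisocoumarin, so no aryl C–O coupling is needed.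
- Isocoumarin ⇒ methyl orsellinate by lateral acylation with a hexanoyl Weinreb amide and lactonisation. Ring A is bought, ring B is closed first, ring C last.

Key step: step 8

Assumption: the target has no stereocentre; the sp3 centres that arise on the way are formed without control and are erased later, and the 1,3-dione is drawn as its triketo tautomer although it should exist largely as enols.

**Route**

Step 1
Reactants: 1 methyl orsellinate; 2 benzyl bromide
Product: 3 methyl 2,4-bis(benzyloxy)-6-methylbenzoate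
Conditions: BnBr (2.4 equiv), K2CO3 (3 equiv), DMF, 60 °C
Reagents that add atoms: benzyl bromide 2, BrCc1ccccc1
Why: Williamson ether synthesis, in which both phenoxides (the chelated one needs the warm dipolar solvent) are O-benzylated by SN2 while the hindered methyl ester is untouched.

Step 2
Reactants: 4 hexanoyl chloride; 5 N,O-dimethylhydroxylamine hydrochloride
Product: 6 N-methoxy-N-methylhexanamide
Conditions: K2CO3, CH2Cl2/H2O, 0 °C → rt
Reagents that add atoms: N,O-dimethylhydroxylamine hydrochloride 5, CNOC.Cl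
Why: Schotten–Baumann acylation of the amine set free in the two-phase mixture should give the Weinreb amide cleanly.

Step 3
Reactants: 3 methyl 2,4-bis(benzyloxy)-6-methylbenzoate; 6 N-methoxy-N-methylhexanamide
Product: 8 methyl 2,4-bis(benzyloxy)-6-(2-oxoheptyl)benzoate, via lithiated toluate 7 (not isolated)
Conditions: LDA (1.2 equiv), THF, −78 °C; then 6, −78 → 0 °C; 1 M HCl
Reagents that add atoms: N-methoxy-N-methylhexanamide 6, CCCCCC(=O)N(C)OC
Why: Lateral (benzylic) lithiation of the o-toluate followed by Weinreb ketone synthesis, the N-methoxy chelate holding the tetrahedral adduct until the quench so that the acidic benzylic ketone is not present in the basic mixture.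

Step 4
Reactants: 8 methyl 2,4-bis(benzyloxy)-6-(2-oxoheptyl)benzoate
Product: 9 6,8-bis(benzyloxy)-3-pentyl-1H-isochromen-1-one
Conditions: TsOH·H2O (10 mol%), toluene, 90 °C
Reagents that add atoms: none
Why: Acid-catalysed enol lactonisation (the ketone enol displaces methanol from the ester) closes ring B as the conjugated isocoumarin, and acid is chosen over base so that Claisen closure to a naphthalene-1,3-diol cannot compete.

Step 5
Reactants: 9 6,8-bis(benzyloxy)-3-pentyl-1H-isochromen-1-one
Product: 10 6-(benzyloxy)-8-hydroxy-3-pentyl-1H-isochromen-1-one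
Conditions: BCl3 (1.1 equiv), CH2Cl2, −78 °C; then H2O
Reagents that add atoms: none
Why: Chelation-directed Lewis acid ether cleavage, in which BCl3 bound between the lactone carbonyl and the peri O8 ether removes only that benzyl group at low temperature and leaves the O6 benzyl ether.

Step 6
Reactants: 10 6-(benzyloxy)-8-hydroxy-3-pentyl-1H-isochromen-1-one; 11 dimethyl (1-diazo-2-oxopropyl)phosphonate
Product: 12 dimethyl (1-{[6-(benzyloxy)-1-oxo-3-pentyl-1H-isochromen-8-yl]oxy}-2-oxopropyl)phosphonate (racemic)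
Conditions: Rh2(OAc)4 (2 mol%), toluene, 90 °C, 11 (1.5 equiv) added slowly
Reagents that add atoms: dimethyl (1-diazo-2-oxopropyl)phosphonate 11, COP(=O)(OC)C(=[N+]=[N-])C(C)=O
Why: Rhodium carbenoid O–H insertion (attack of the phenol oxygen on the electrophilic carbenoid, then proton shift) makes the hindered ether C–O bond at an sp3 carbon; the new stereocentre is formed racemic and is removed in step 7.

Step 7
Reactants: 12 dimethyl (1-{[6-(benzyloxy)-1-oxo-3-pentyl-1H-isochromen-8-yl]oxy}-2-oxopropyl)phosphonate; 13 hexanal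
Product: 14 (Z)-3-{[6-(benzyloxy)-1-oxo-3-pentyl-1H-isochromen-8-yl]oxy}non-3-en-2-one
Conditions: LiCl, DBU, MeCN, 0 °C → rt (DBU added last)
Reagents that add atoms: hexanal 13, CCCCCC=O
Why: Horner–Wadsworth–Emmons olefination under Masamune–Roush conditions, mild enough for the enolisable aldehyde and the lactone, should place the acetyl group trans to the pentyl chain (Z descriptor), and either alkene isomer would serve in step 8.

Step 8
Reactants: 14 (Z)-3-{[6-(benzyloxy)-1-oxo-3-pentyl-1H-isochromen-8-yl]oxy}non-3-en-2-one; 15 dibenzyl malonate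
Product: 17 benzyl 3-{[6-(benzyloxy)-1-oxo-3-pentyl-1H-isochromen-8-yl]oxy}-4,6-dioxo-2-pentylcyclohexane-1-carboxylate, via Michael adduct 16 (not isolated)
Conditions: 15 (1.2 equiv), KOtBu (1.1 equiv), THF, 0 → 50 °C; then 1 M HCl
Reagents that add atoms: dibenzyl malonate 15, O=C(CC(=O)OCc1ccccc1)OCc1ccccc1
Why: Proposed new method: the potassium enolate of dibenzyl malonate adds in a Michael reaction to the pentyl-bearing β-carbon of the enone (bond C1'–C6'), the adduct equilibrates by proton transfer to the methyl ketone enolate, and this attacks one benzyl ester in a Claisen condensation (bond C2'–C3'), the benzyl oxide released deprotonating the acidic 1,3-dione and so pulling the sequence forward. The closest known reaction is the Michael–Claisen annulation of malonic esters with 3-alken-2-ones to 5-alkylcyclohexane-1,3-dione carboxylates; new here is the α-aryloxy group on the acceptor, which lowers its electrophilicity by lone-pair donation but leaves the acetyl group in control of the polarity. Ring C closes in a 6-exo-trig mode, an enolate carbon attacking an ester carbonyl whose C=O lies outside the forming ring. The three sp3 centres formed (C1', C5', C6') are not controlled and need not be, since all are erased in step 10. The step needs attack at the β-carbon and closure through the methyl group: the enone polarity secures the first, and closure through the other α-carbon (C5') would give a four-membered ring; the ring B lactone should be spared because the strong base is used up by the malonate and the released alkoxide by the product.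

Step 9
Reactants: 17 benzyl 3-{[6-(benzyloxy)-1-oxo-3-pentyl-1H-isochromen-8-yl]oxy}-4,6-dioxo-2-pentylcyclohexane-1-carboxylate
Product: 18 benzyl 5-{[6-(benzyloxy)-1-oxo-3-pentyl-1H-isochromen-8-yl]oxy}-6-pentyl-2,4-bis[(trimethylsilyl)oxy]cyclohexa-1,3-diene-1-carboxylate
Conditions: TMSOTf (2.4 equiv), Et3N (3 equiv), CH2Cl2, 0 °C; evaporation, pentane, filtration under argon; used crude
Reagents that add atoms: trimethylsilyl trifluoromethanesulfonate, C[Si](C)(C)OS(=O)(=O)C(F)(F)F
Why: Soft enolisation and O-silylation of the 1,3-dione and of the β-keto ester should give the bis(silyl) dienol ether, and any regioisomeric dienol ether formed beside it would converge on the same arene in step 10.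

Step 10
Reactants: 18 benzyl 5-{[6-(benzyloxy)-1-oxo-3-pentyl-1H-isochromen-8-yl]oxy}-6-pentyl-2,4-bis[(trimethylsilyl)oxy]cyclohexa-1,3-diene-1-carboxylate
Product: 20 benzyl 3-{[6-(benzyloxy)-1-oxo-3-pentyl-1H-isochromen-8-yl]oxy}-4,6-dihydroxy-2-pentylbenzoate, via bis-silyl aryl ether 19 (not isolated)
Conditions: DDQ (1.05 equiv), toluene, 0 °C → rt; then 1 M HCl, THF
Reagents that add atoms: none
Why: Quinone dehydrogenation of a silyloxy cyclohexadiene (hydride abstraction from C6', proton loss from C5') aromatises ring C under neutral conditions that keep the benzyl ester, the benzyl ether and the C5'–O bond, and the labile aryl silyl ethers are hydrolysed in the acidic work-up.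

Step 11
Reactants: 20 benzyl 3-{[6-(benzyloxy)-1-oxo-3-pentyl-1H-isochromen-8-yl]oxy}-4,6-dihydroxy-2-pentylbenzoate
Product: 21 4,6-dihydroxy-3-[(6-hydroxy-1-oxo-3-pentyl-1H-isochromen-8-yl)oxy]-2-pentylbenzoic acid
Conditions: H2 (1 atm), Pd/C (10%), EtOAc, rt, stopped after uptake of two equivalents
Reagents that add atoms: none
Why: Hydrogenolysis of the benzyl ester and the benzyl aryl ether over palladium on carbon is much faster than reduction of the trisubstituted C3–C4 enol-lactone alkene, so the isocoumarin should survive.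

**Compound list**

1 | methyl orsellinate (methyl 2,4-dihydroxy-6-methylbenzoate) | COC(=O)c1c(C)cc(O)cc1O | starting material
2 | benzyl bromide | BrCc1ccccc1 | starting material
3 | methyl 2,4-bis(benzyloxy)-6-methylbenzoate | COC(=O)c1c(C)cc(OCc2ccccc2)cc1OCc1ccccc1 | intermediate
4 | hexanoyl chloride | CCCCCC(=O)Cl | starting material
5 | N,O-dimethylhydroxylamine hydrochloride | CNOC.Cl | starting material
6 | N-methoxy-N-methylhexanamide | CCCCCC(=O)N(C)OC | intermediate
7 | methyl 2,4-bis(benzyloxy)-6-(lithiomethyl)benzoate; not isolated | [Li]Cc1cc(OCc2ccccc2)cc(OCc2ccccc2)c1C(=O)OC | intermediate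
8 | methyl 2,4-bis(benzyloxy)-6-(2-oxoheptyl)benzoate | CCCCCC(=O)Cc1cc(OCc2ccccc2)cc(OCc2ccccc2)c1C(=O)OC | intermediate
9 | 6,8-bis(benzyloxy)-3-pentyl-1H-isochromen-1-one | CCCCCc1cc2cc(OCc3ccccc3)cc(OCc3ccccc3)c2c(=O)o1 | intermediate
10 | 6-(benzyloxy)-8-hydroxy-3-pentyl-1H-isochromen-1-one | CCCCCc1cc2cc(OCc3ccccc3)cc(O)c2c(=O)o1 | intermediate
11 | dimethyl (1-diazo-2-oxopropyl)phosphonate | COP(=O)(OC)C(=[N+]=[N-])C(C)=O | starting material
12 | dimethyl (1-{[6-(benzyloxy)-1-oxo-3-pentyl-1H-isochromen-8-yl]oxy}-2-oxopropyl)phosphonate; racemic | CCCCCc1cc2cc(OCc3ccccc3)cc(OC(C(C)=O)P(=O)(OC)OC)c2c(=O)o1 | intermediate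
13 | hexanal | CCCCCC=O | starting material
14 | (Z)-3-{[6-(benzyloxy)-1-oxo-3-pentyl-1H-isochromen-8-yl]oxy}non-3-en-2-one | CCCCC/C=C(\Oc1cc(OCc2ccccc2)cc2cc(CCCCC)oc(=O)c12)C(C)=O | intermediate
15 | dibenzyl malonate | O=C(CC(=O)OCc1ccccc1)OCc1ccccc1 | starting material
16 | dibenzyl 2-(3-{[6-(benzyloxy)-1-oxo-3-pentyl-1H-isochromen-8-yl]oxy}-2-oxononan-4-yl)propanedioate; diastereomer mixture, not isolated | CCCCCC(C(Oc1cc(OCc2ccccc2)cc2cc(CCCCC)oc(=O)c12)C(C)=O)C(C(=O)OCc1ccccc1)C(=O)OCc1ccccc1 | intermediate
17 | benzyl 3-{[6-(benzyloxy)-1-oxo-3-pentyl-1H-isochromen-8-yl]oxy}-4,6-dioxo-2-pentylcyclohexane-1-carboxylate; mixture of diastereomers and enol forms | CCCCCC1C(Oc2cc(OCc3ccccc3)cc3cc(CCCCC)oc(=O)c23)C(=O)CC(=O)C1C(=O)OCc1ccccc1 | intermediate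
18 | benzyl 5-{[6-(benzyloxy)-1-oxo-3-pentyl-1H-isochromen-8-yl]oxy}-6-pentyl-2,4-bis[(trimethylsilyl)oxy]cyclohexa-1,3-diene-1-carboxylate; diastereomer mixture | CCCCCC1C(Oc2cc(OCc3ccccc3)cc3cc(CCCCC)oc(=O)c23)C(O[Si](C)(C)C)=CC(O[Si](C)(C)C)=C1C(=O)OCc1ccccc1 | intermediate
19 | benzyl 3-{[6-(benzyloxy)-1-oxo-3-pentyl-1H-isochromen-8-yl]oxy}-2-pentyl-4,6-bis[(trimethylsilyl)oxy]benzoate; not isolated | CCCCCc1cc2cc(OCc3ccccc3)cc(Oc3c(O[Si](C)(C)C)cc(O[Si](C)(C)C)c(C(=O)OCc4ccccc4)c3CCCCC)c2c(=O)o1 | intermediate
20 | benzyl 3-{[6-(benzyloxy)-1-oxo-3-pentyl-1H-isochromen-8-yl]oxy}-4,6-dihydroxy-2-pentylbenzoate | CCCCCc1cc2cc(OCc3ccccc3)cc(Oc3c(O)cc(O)c(C(=O)OCc4ccccc4)c3CCCCC)c2c(=O)o1 | intermediate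
21 | 4,6-dihydroxy-3-[(6-hydroxy-1-oxo-3-pentyl-1H-isochromen-8-yl)oxy]-2-pentylbenzoic acid | CCCCCc1cc2cc(O)cc(Oc3c(O)cc(O)c(C(=O)O)c3CCCCC)c2c(=O)o1 | target

**Step count**

Total step count: 11.
Longest linear sequence: 10 steps (steps 1 and 3 to 11, from methyl orsellinate 1).

**Steps most likely to fail**

1. Step 8 (proposed new method). The α-aryloxy oxygen feeds electron density into the enone, so conjugate addition may be slow. Retro-Michael equilibration, or acyl transfer from the peri lactone of ring B to the malonate or to the transient C5' enolate, may then overtake the Claisen closure.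

   The fallback uses known chemistry only, sets out from phenol 10 and comes back to the route at target 21. Commercial olivetol (5-pentylbenzene-1,3-diol) is benzylated with 2 (K2CO3, DMF) to 1,3-bis(benzyloxy)-5-pentylbenzene F1. N-Iodosuccinimide (MeCN, catalytic CF3CO2H) should iodinate F1 para to one ether oxygen and next to the pentyl chain, giving 1,5-bis(benzyloxy)-2-iodo-3-pentylbenzene F2. An Ullmann ether coupling of F2 with 10 (CuI, picolinic acid, K3PO4, DMSO, 90 °C) gives 8-[2,4-bis(benzyloxy)-6-pentylphenoxy]-6-(benzyloxy)-3-pentyl-1H-isochromen-1-one F3. Vilsmeier–Haack formylation (POCl3, DMF) at the ring C position para to a benzyloxy group and next to the pentyl chain gives 4,6-bis(benzyloxy)-3-{[6-(benzyloxy)-1-oxo-3-pentyl-1H-isochromen-8-yl]oxy}-2-pentylbenzaldehyde F4. Pinnick oxidation (NaClO2, NaH2PO4, 2-methylbut-2-ene, tBuOH/H2O) gives 4,6-bis(benzyloxy)-3-{[6-(benzyloxy)-1-oxo-3-pentyl-1H-isochromen-8-yl]oxy}-2-pentylbenzoic acid F5, and hydrogenolysis (H2, Pd/C, EtOAc) of the three benzyl ethers gives 21.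

2. Step 6. The phenol is hydrogen-bonded to the lactone carbonyl and crowded by it, so oxonium ylide formation may be slow. The carbenoid may then add to the C3–C4 enol-lactone alkene or dimerise.

   The fallback sets out from 10 and comes back at 12, replacing carbene insertion by a polar substitution. Commercial dimethyl (2-oxopropyl)phosphonate is chlorinated (SO2Cl2, CH2Cl2, 0 °C) to dimethyl (1-chloro-2-oxopropyl)phosphonate F6. The potassium phenoxide of 10 (K2CO3, DMF, rt) then displaces chloride from F6 in a Williamson-type SN2 reaction, of the kind by which 2-chloroacetoacetates O-alkylate phenols, to give 12.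

3. Step 10. The allylic C5'–O bond of the silyl dienol ether may ionise, so that the aryloxide is lost and ring C aromatises without oxidation. The quinone may also attack the benzyl ethers before hydride abstraction is complete.

   The fallback sets out from dione 17 (steps 9 and 10 are both left out) and comes back at 20 by halogenation and dehydrohalogenation. Bromine (1.0 equiv) in DMF at 0 °C should brominate the enolised dione at the carbon between the two ring carbonyls, giving benzyl 5-bromo-3-{[6-(benzyloxy)-1-oxo-3-pentyl-1H-isochromen-8-yl]oxy}-4,6-dioxo-2-pentylcyclohexane-1-carboxylate F7. Gentle warming, kept as low as completes the reaction so that the hydrogen bromide formed spares the benzyl groups, should then bring about loss of HBr and tautomerisation to 20.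

**Further compounds**

F1 | step 8 | 1,3-bis(benzyloxy)-5-pentylbenzene | CCCCCc1cc(OCc2ccccc2)cc(OCc2ccccc2)c1
F2 | step 8 | 1,5-bis(benzyloxy)-2-iodo-3-pentylbenzene | CCCCCc1cc(OCc2ccccc2)cc(OCc2ccccc2)c1I
F3 | step 8 | 8-[2,4-bis(benzyloxy)-6-pentylphenoxy]-6-(benzyloxy)-3-pentyl-1H-isochromen-1-one | CCCCCc1cc2cc(OCc3ccccc3)cc(Oc3c(OCc4ccccc4)cc(OCc4ccccc4)cc3CCCCC)c2c(=O)o1
F4 | step 8 | 4,6-bis(benzyloxy)-3-{[6-(benzyloxy)-1-oxo-3-pentyl-1H-isochromen-8-yl]oxy}-2-pentylbenzaldehyde | CCCCCc1cc2cc(OCc3ccccc3)cc(Oc3c(OCc4ccccc4)cc(OCc4ccccc4)c(C=O)c3CCCCC)c2c(=O)o1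
F5 | step 8 | 4,6-bis(benzyloxy)-3-{[6-(benzyloxy)-1-oxo-3-pentyl-1H-isochromen-8-yl]oxy}-2-pentylbenzoic acid | CCCCCc1cc2cc(OCc3ccccc3)cc(Oc3c(OCc4ccccc4)cc(OCc4ccccc4)c(C(=O)O)c3CCCCC)c2c(=O)o1
F6 | step 6 | dimethyl (1-chloro-2-oxopropyl)phosphonate | COP(=O)(OC)C(Cl)C(C)=O
F7 | step 10 | benzyl 5-bromo-3-{[6-(benzyloxy)-1-oxo-3-pentyl-1H-isochromen-8-yl]oxy}-4,6-dioxo-2-pentylcyclohexane-1-carboxylate | CCCCCC1C(Oc2cc(OCc3ccccc3)cc3cc(CCCCC)oc(=O)c23)C(=O)C(Br)C(=O)C1C(=O)OCc1ccccc1
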